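**Retrosynthetic overview**
1. The target is traced back to its bis-silyl, 5,8-di-O-methyl chalcone (oxidative demethylation, reduction and desilylation last), and that to a 6-acetylchromene plus 4-silyloxybenzaldehyde (aldol condensation), the acetyl group coming from a 6-formylchromene.
2. The pyran is the only ring made; both benzene rings are bought. It is closed at the C4–C4a bond by gold-catalysed hydroarylation of an (S)-aryl propargyl ether. The strategy rests on one feature: in the benzo ring C4a is the only unsubstituted carbon ortho to O1, because C8 bears oxygen, so an ethynyl group on C2 can be joined to C4a while the C2–O1 bond and the C2 stereocentre stay untouched.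
3. The O1–C8a bond comes from fluoride displacement on 4-fluoro-2,5-dimethoxybenzaldehyde by the (S)-tertiary alkynol.
4. The alkynol comes from fragmentation of an epoxy chloride, made by Sharpless epoxidation of 7-silyloxy-6,7-dihydrogeraniol (from geranyl acetate). This epoxidation sets C2.

Key step: step 8

Remark: the carbinol centres created in steps 9 and 12 and the chloroalkene geometry of the intermediate in step 6 are not controlled and are drawn without descriptors, since each is removed in the next operation; from step 8 on the 2H-chromene is kept from ultraviolet light and prolonged heating, because reversible electrocyclic ring opening would racemise C2.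

**Route**

Step 1
Reactants: 1 geranyl acetate
Product: 3 (E)-7-hydroxy-3,7-dimethyloct-2-en-1-yl acetate, via organomercurial 2 (not isolated)
Conditions: Hg(OAc)2, THF/H2O, rt; then aq. NaOH, NaBH4, 0 °C
Reagents that add atoms: water, O
Why: Markovnikov oxymercuration–demercuration should hydrate only the electron-rich 6,7-alkene, since the 2,3-alkene is deactivated by the allylic acetate, and the short cold borohydride treatment should leave the ester intact.

Step 2
Reactants: 3 (E)-7-hydroxy-3,7-dimethyloct-2-en-1-yl acetate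
Product: 4 (E)-3,7-dimethyl-7-(triethylsilyloxy)oct-2-en-1-yl acetate
Conditions: Et3SiOTf, 2,6-lutidine, CH2Cl2, −78 → 0 °C
Reagents that add atoms: triethylsilyl trifluoromethanesulfonate, CC[Si](CC)(CC)OS(=O)(=O)C(F)(F)F
Why: Silylation of a hindered tertiary alcohol with a silyl triflate and lutidine is reliable and masks the only other hydroxyl that could form an alkoxide in steps 6 and 7.

Step 3
Reactants: 4 (E)-3,7-dimethyl-7-(triethylsilyloxy)oct-2-en-1-yl acetate
Product: 5 (E)-3,7-dimethyl-7-(triethylsilyloxy)oct-2-en-1-ol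
Conditions: K2CO3, MeOH, 0 °C → rt
Reagents that add atoms: none
Why: Base-catalysed transesterification (methanolysis) should free the primary allylic alcohol needed to direct the epoxidation, and a hindered tertiary triethylsilyl ether should withstand K2CO3 in methanol.

Step 4
Reactants: 5 (E)-3,7-dimethyl-7-(triethylsilyloxy)oct-2-en-1-ol
Product: 6 [(2S,3S)-3-methyl-3-[4-methyl-4-(triethylsilyloxy)pentyl]oxiran-2-yl]methanol
Conditions: Ti(OiPr)4 (cat.), L-(+)-diethyl tartrate (cat.), t-BuOOH, 4 Å MS, CH2Cl2, −20 °C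
Reagents that add atoms: tert-butyl hydroperoxide, CC(C)(C)OO
Why: Sharpless asymmetric epoxidation with L-(+)-tartrate should deliver oxygen to the face of this (E)-allylic alcohol that gives the (2S,3S)-epoxide, as it does for geraniol, so the quaternary carbon that becomes C2 of the chromene is set S by the catalyst.

Step 5
Reactants: 6 [(2S,3S)-3-methyl-3-[4-methyl-4-(triethylsilyloxy)pentyl]oxiran-2-yl]methanol
Product: 7 (2S,3R)-3-(chloromethyl)-2-methyl-2-[4-methyl-4-(triethylsilyloxy)pentyl]oxirane (same spatial arrangement as 6; the CH descriptor changes only because CH2Cl outranks the ring carbon)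
Conditions: PPh3, CCl4, NaHCO3, reflux
Reagents that add atoms: tetrachloromethane, ClC(Cl)(Cl)Cl
Why: Appel chlorination should convert the primary alcohol into the chloride under buffered neutral conditions that leave the epoxide and the silyl ether alone.

Step 6
Reactants: 7 (2S,3R)-3-(chloromethyl)-2-methyl-2-[4-methyl-4-(triethylsilyloxy)pentyl]oxirane
Product: 9 (3S)-3,7-dimethyl-7-(triethylsilyloxy)oct-1-yn-3-ol, via chloroalkenyl alkoxide 8 (not isolated)
Conditions: LiN(iPr)2 (3.5 equiv), THF, −78 → −30 °C; aq. NH4Cl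
Reagents that add atoms: none
Why: Base-induced fragmentation of a 2,3-epoxy chloride to a propargylic alcohol: deprotonation at CH2Cl opens the epoxide by β-elimination, the chloroalkenyl alkoxide then loses HCl to give the terminal alkyne, and the C–O bond at the quaternary carbon is never broken, so its S configuration is retained.

Step 7
Reactants: 9 (3S)-3,7-dimethyl-7-(triethylsilyloxy)oct-1-yn-3-ol; 10 4-fluoro-2,5-dimethoxybenzaldehyde
Product: 11 4-{[(3S)-3,7-dimethyl-7-(triethylsilyloxy)oct-1-yn-3-yl]oxy}-2,5-dimethoxybenzaldehyde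
Conditions: KN(SiMe3)2 (1.05 equiv), THF, 0 °C; then 10, DMF, 0 °C → rt
Reagents that add atoms: none
Why: Nucleophilic aromatic substitution (addition–elimination) of the fluoride para to the non-enolisable formyl group by the potassium tertiary alkoxide forms the O1–C8a bond at the aryl carbon, so the carbinol stereocentre is not touched.

Step 8
Reactants: 11 4-{[(3S)-3,7-dimethyl-7-(triethylsilyloxy)oct-1-yn-3-yl]oxy}-2,5-dimethoxybenzaldehyde
Product: 12 (2S)-5,8-dimethoxy-2-methyl-2-[4-methyl-4-(triethylsilyloxy)pentyl]-2H-chromene-6-carbaldehyde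
Conditions: Ph3PAuNTf2 (3 mol%), CH2Cl2, 0 °C → rt, dark
Reagents that add atoms: none
Why: Cationic monovalent gold from Ph3PAuNTf2 coordinates the terminal alkyne, C4a of the arene attacks the terminal alkyne carbon anti to gold, and rearomatisation followed by protodeauration of the vinylgold species gives the C3=C4 alkene. The closest known reaction type is the gold- or platinum-catalysed intramolecular hydroarylation of aryl propargyl ethers to 2H-chromenes. The pyran ring closes in the 6-endo-dig mode with formation of the C4–C4a bond. No stereocentre is formed, and the S centre at C2 is carried over unchanged because C2–O1 is never broken, unlike the thermal propargyl Claisen path, which runs through an achiral ortho-quinone methide. The step needs 6-endo rather than 5-exo closure, reaction at C4a only, and no heterolysis of the tertiary propargylic C2–O1 bond: the terminal alkyne on a quaternary carbon favours attack at its unhindered end, C4a is the only free position ortho to O1 (C8 carries a methoxy group) and is activated by O1 and the C5 methoxy group while lying meta to the formyl group, and a preformed, silver-free and acid-free catalyst in CH2Cl2 at low temperature should keep ionisation from competing.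

Step 9
Reactants: 12 (2S)-5,8-dimethoxy-2-methyl-2-[4-methyl-4-(triethylsilyloxy)pentyl]-2H-chromene-6-carbaldehyde
Product: 13 1-{(2S)-5,8-dimethoxy-2-methyl-2-[4-methyl-4-(triethylsilyloxy)pentyl]-2H-chromen-6-yl}ethanol (epimer mixture at the carbinol carbon)
Conditions: MeMgBr, THF, −78 → 0 °C; aq. NH4Cl
Reagents that add atoms: methylmagnesium bromide, C[Mg]Br
Why: Grignard addition to the aryl aldehyde should be clean, and the new carbinol centre need not be controlled because it is oxidised in the next step.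

Step 10
Reactants: 13 1-{(2S)-5,8-dimethoxy-2-methyl-2-[4-methyl-4-(triethylsilyloxy)pentyl]-2H-chromen-6-yl}ethanol
Product: 14 1-{(2S)-5,8-dimethoxy-2-methyl-2-[4-methyl-4-(triethylsilyloxy)pentyl]-2H-chromen-6-yl}ethanone
Conditions: Dess–Martin periodinane, NaHCO3, CH2Cl2, rt
Reagents that add atoms: none
Why: Dess–Martin oxidation of the secondary benzylic alcohol under buffered conditions should give the methyl ketone without touching the chromene alkene or the silyl ether.

Step 11
Reactants: 15 4-hydroxybenzaldehyde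
Product: 16 4-(tert-butyldimethylsilyloxy)benzaldehyde
Conditions: t-BuMe2SiCl, imidazole, DMF, rt
Reagents that add atoms: tert-butyldimethylsilyl chloride, CC(C)(C)[Si](C)(C)Cl
Why: Imidazole-promoted silylation masks the phenol, which would otherwise quench the enolate in step 12 and be open to oxidation in step 14.

Step 12
Reactants: 14 1-{(2S)-5,8-dimethoxy-2-methyl-2-[4-methyl-4-(triethylsilyloxy)pentyl]-2H-chromen-6-yl}ethanone; 16 4-(tert-butyldimethylsilyloxy)benzaldehyde
Product: 17 3-[4-(tert-butyldimethylsilyloxy)phenyl]-1-{(2S)-5,8-dimethoxy-2-methyl-2-[4-methyl-4-(triethylsilyloxy)pentyl]-2H-chromen-6-yl}-3-hydroxypropan-1-one (epimer mixture at the carbinol carbon)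
Conditions: LiN(SiMe3)2, THF, −78 °C; then 16; aq. NH4Cl
Reagents that add atoms: none
Why: Directed aldol addition of the lithium enolate of a ketone with one enolisable site to a non-enolisable aldehyde avoids the hydroxide that would cleave the aryl silyl ether, and the new carbinol centre is removed in the next step.

Step 13
Reactants: 17 3-[4-(tert-butyldimethylsilyloxy)phenyl]-1-{(2S)-5,8-dimethoxy-2-methyl-2-[4-methyl-4-(triethylsilyloxy)pentyl]-2H-chromen-6-yl}-3-hydroxypropan-1-one
Product: 19 (E)-3-[4-(tert-butyldimethylsilyloxy)phenyl]-1-{(2S)-5,8-dimethoxy-2-methyl-2-[4-methyl-4-(triethylsilyloxy)pentyl]-2H-chromen-6-yl}prop-2-en-1-one, via mesylate 18 (not isolated)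
Conditions: MsCl, Et3N, CH2Cl2, 0 °C → rt
Reagents that add atoms: none
Why: Mesylation of the β-hydroxy ketone followed by E1cB elimination should give the conjugated enone in the favoured E geometry with aryl and acyl groups trans.

Step 14
Reactants: 19 (E)-3-[4-(tert-butyldimethylsilyloxy)phenyl]-1-{(2S)-5,8-dimethoxy-2-methyl-2-[4-methyl-4-(triethylsilyloxy)pentyl]-2H-chromen-6-yl}prop-2-en-1-one
Product: 21 (E)-3-[4-(tert-butyldimethylsilyloxy)phenyl]-1-{(2S)-5,8-dihydroxy-2-methyl-2-[4-methyl-4-(triethylsilyloxy)pentyl]-2H-chromen-6-yl}prop-2-en-1-one, via quinone 20 (not isolated)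
Conditions: (NH4)2Ce(NO3)6 (2.2 equiv), MeCN/H2O, 0 °C; then aq. Na2S2O4, EtOAc, rt
Reagents that add atoms: water, O
Why: Oxidative demethylation of the para-dimethoxyarene by tetravalent cerium (water adds at the two methoxy-bearing carbons and methanol leaves) should give the 5,8-quinone, which dithionite reduces at once to the hydroquinone while the enone and the chromene alkene stay unreduced at room temperature.

Step 15
Reactants: 21 (E)-3-[4-(tert-butyldimethylsilyloxy)phenyl]-1-{(2S)-5,8-dihydroxy-2-methyl-2-[4-methyl-4-(triethylsilyloxy)pentyl]-2H-chromen-6-yl}prop-2-en-1-one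
Product: 22 (E)-1-[(2S)-5,8-dihydroxy-2-(4-hydroxy-4-methylpentyl)-2-methyl-2H-chromen-6-yl]-3-(4-hydroxyphenyl)prop-2-en-1-one
Conditions: HF·pyridine, pyridine, THF, 0 °C → rt, argon
Reagents that add atoms: none
Why: Fluoride-driven desilylation should remove the aryl and the tertiary alkyl silyl ethers under mildly acidic, non-oxidising conditions that spare the hydroquinone, the enone, the tertiary alcohol and the chromene.

**Compound list**
1 | geranyl acetate | CC(C)=CCC/C(C)=C/COC(C)=O | starting material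
2 | (E)-6-(acetoxymercurio)-7-hydroxy-3,7-dimethyloct-2-en-1-yl acetate (formed and reduced in the flask in step 1) | CC(=O)OC/C=C(\C)CCC([Hg]OC(C)=O)C(C)(C)O | intermediate
3 | (E)-7-hydroxy-3,7-dimethyloct-2-en-1-yl acetate | CC(=O)OC/C=C(\C)CCCC(C)(C)O | intermediate
4 | (E)-3,7-dimethyl-7-(triethylsilyloxy)oct-2-en-1-yl acetate | CC(=O)OC/C=C(\C)CCCC(C)(C)O[Si](CC)(CC)CC | intermediate
5 | (E)-3,7-dimethyl-7-(triethylsilyloxy)oct-2-en-1-ol | OC/C=C(\C)CCCC(C)(C)O[Si](CC)(CC)CC | intermediate
6 | [(2S,3S)-3-methyl-3-[4-methyl-4-(triethylsilyloxy)pentyl]oxiran-2-yl]methanol | OC[C@@H]1O[C@@]1(C)CCCC(C)(C)O[Si](CC)(CC)CC | intermediate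
7 | (2S,3R)-3-(chloromethyl)-2-methyl-2-[4-methyl-4-(triethylsilyloxy)pentyl]oxirane | ClC[C@@H]1O[C@@]1(C)CCCC(C)(C)O[Si](CC)(CC)CC | intermediate
8 | lithium (3S)-1-chloro-3,7-dimethyl-7-(triethylsilyloxy)oct-1-en-3-olate (formed and consumed in the flask in step 6) | ClC=C[C@@](C)(O[Li])CCCC(C)(C)O[Si](CC)(CC)CC | intermediate
9 | (3S)-3,7-dimethyl-7-(triethylsilyloxy)oct-1-yn-3-ol | C#C[C@](C)(CCCC(C)(C)O[Si](CC)(CC)CC)O | intermediate
10 | 4-fluoro-2,5-dimethoxybenzaldehyde | COc1cc(F)c(OC)cc1C=O | starting material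
11 | 4-{[(3S)-3,7-dimethyl-7-(triethylsilyloxy)oct-1-yn-3-yl]oxy}-2,5-dimethoxybenzaldehyde | C#C[C@](C)(CCCC(C)(C)O[Si](CC)(CC)CC)Oc1cc(OC)c(C=O)cc1OC | intermediate
12 | (2S)-5,8-dimethoxy-2-methyl-2-[4-methyl-4-(triethylsilyloxy)pentyl]-2H-chromene-6-carbaldehyde | CC[Si](CC)(CC)OC(C)(C)CCC[C@@]1(C)C=Cc2c(OC)c(C=O)cc(OC)c2O1 | intermediate
13 | 1-{(2S)-5,8-dimethoxy-2-methyl-2-[4-methyl-4-(triethylsilyloxy)pentyl]-2H-chromen-6-yl}ethanol | CC[Si](CC)(CC)OC(C)(C)CCC[C@@]1(C)C=Cc2c(OC)c(C(C)O)cc(OC)c2O1 | intermediate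
14 | 1-{(2S)-5,8-dimethoxy-2-methyl-2-[4-methyl-4-(triethylsilyloxy)pentyl]-2H-chromen-6-yl}ethanone | CC[Si](CC)(CC)OC(C)(C)CCC[C@@]1(C)C=Cc2c(OC)c(C(C)=O)cc(OC)c2O1 | intermediate
15 | 4-hydroxybenzaldehyde | O=Cc1ccc(O)cc1 | starting material
16 | 4-(tert-butyldimethylsilyloxy)benzaldehyde | CC(C)(C)[Si](C)(C)Oc1ccc(C=O)cc1 | intermediate
17 | 3-[4-(tert-butyldimethylsilyloxy)phenyl]-1-{(2S)-5,8-dimethoxy-2-methyl-2-[4-methyl-4-(triethylsilyloxy)pentyl]-2H-chromen-6-yl}-3-hydroxypropan-1-one | CC[Si](CC)(CC)OC(C)(C)CCC[C@@]1(C)C=Cc2c(OC)c(C(=O)CC(O)c3ccc(O[Si](C)(C)C(C)(C)C)cc3)cc(OC)c2O1 | intermediate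
18 | methanesulfonate of 17 at the benzylic hydroxyl (formed and eliminated in the flask in step 13) | CC[Si](CC)(CC)OC(C)(C)CCC[C@@]1(C)C=Cc2c(OC)c(C(=O)CC(OS(C)(=O)=O)c3ccc(O[Si](C)(C)C(C)(C)C)cc3)cc(OC)c2O1 | intermediate
19 | (E)-3-[4-(tert-butyldimethylsilyloxy)phenyl]-1-{(2S)-5,8-dimethoxy-2-methyl-2-[4-methyl-4-(triethylsilyloxy)pentyl]-2H-chromen-6-yl}prop-2-en-1-one | CC[Si](CC)(CC)OC(C)(C)CCC[C@@]1(C)C=Cc2c(OC)c(C(=O)/C=C/c3ccc(O[Si](C)(C)C(C)(C)C)cc3)cc(OC)c2O1 | intermediate
20 | (2S)-6-{(E)-3-[4-(tert-butyldimethylsilyloxy)phenyl]prop-2-enoyl}-2-methyl-2-[4-methyl-4-(triethylsilyloxy)pentyl]-2H-chromene-5,8-dione (formed and reduced in step 14) | CC[Si](CC)(CC)OC(C)(C)CCC[C@@]1(C)C=CC2=C(O1)C(=O)C=C(C(=O)/C=C/c3ccc(O[Si](C)(C)C(C)(C)C)cc3)C2=O | intermediate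
21 | (E)-3-[4-(tert-butyldimethylsilyloxy)phenyl]-1-{(2S)-5,8-dihydroxy-2-methyl-2-[4-methyl-4-(triethylsilyloxy)pentyl]-2H-chromen-6-yl}prop-2-en-1-one | CC[Si](CC)(CC)OC(C)(C)CCC[C@@]1(C)C=Cc2c(O)c(C(=O)/C=C/c3ccc(O[Si](C)(C)C(C)(C)C)cc3)cc(O)c2O1 | intermediate
22 | (E)-1-[(2S)-5,8-dihydroxy-2-(4-hydroxy-4-methylpentyl)-2-methyl-2H-chromen-6-yl]-3-(4-hydroxyphenyl)prop-2-en-1-one | CC(C)(O)CCC[C@@]1(C)C=Cc2c(O)c(C(=O)/C=C/c3ccc(O)cc3)cc(O)c2O1 | target

**Step count**
Total: 15 steps. Longest linear sequence: 14 steps (steps 1–10 and 12–15, from geranyl acetate); step 11 is a one-step branch.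

**Steps most likely to fail**

1. Step 8 (gold hydroarylation). The para-formyl group makes the aryloxide a good leaving group and makes the ring less nucleophilic, so gold-assisted heterolysis of the tertiary propargylic C2–O1 bond could outrun ring closure and erode the configuration at C2 or detach the side chain. The fallback sets out from 11 and masks the formyl group so that the arene becomes donor-substituted. Treatment of 11 with 1,2-bis(trimethylsilyloxy)ethane and catalytic Me3SiOTf in CH2Cl2 at −78 °C should give 2-{4-[(3S)-3,7-dimethyl-7-(triethylsilyloxy)oct-1-yn-3-yl]oxy-2,5-dimethoxyphenyl}-1,3-dioxolane F1. Its ring closure with Ph3PAuNTf2 in CH2Cl2 should give the chromene acetal 2-{(2S)-5,8-dimethoxy-2-methyl-2-[4-methyl-4-(triethylsilyloxy)pentyl]-2H-chromen-6-yl}-1,3-dioxolane F2. Hydrolysis of this electron-rich aryl acetal with pyridinium tosylate in wet acetone at rt comes back to the route at 12.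

2. Step 7 (fluoride displacement). Reversible addition of the hindered alkoxide to the formyl carbon, hydride-transfer side reactions of the resulting hemiacetal alkoxide, and slow attack on a ring carrying two methoxy groups could stall the substitution. The fallback sets out from 10 and 9 and uses a nitrile as the activating group. Aldehyde 10 is converted with I2 and aqueous NH3 in THF into 4-fluoro-2,5-dimethoxybenzonitrile F3. Its reaction with the potassium alkoxide of 9 (KN(SiMe3)2, THF/DMF) should give 4-{[(3S)-3,7-dimethyl-7-(triethylsilyloxy)oct-1-yn-3-yl]oxy}-2,5-dimethoxybenzonitrile F4. Reduction with iBu2AlH in toluene at −78 °C and mild aqueous hydrolysis of the aldimine comes back to the route at 11.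

3. Step 14 (oxidative demethylation on the chalcone). Tetravalent cerium could also attack the silyloxystyryl unit or the chromene alkene, acid-promoted loss of the aryl silyl ether could expose a phenol to oxidation, and the very electrophilic cinnamoyl quinone could add water before it is reduced. The fallback sets out from 14 and 15 and moves the oxidation to the simple ketone, then carries the hydroquinone as acetal ethers.
   - Ketone 14 is treated with (NH4)2Ce(NO3)6 in MeCN/H2O at 0 °C to give (2S)-6-acetyl-2-methyl-2-[4-methyl-4-(triethylsilyloxy)pentyl]-2H-chromene-5,8-dione F5, which is reduced without isolation by aqueous Na2S2O4 to 1-{(2S)-5,8-dihydroxy-2-methyl-2-[4-methyl-4-(triethylsilyloxy)pentyl]-2H-chromen-6-yl}ethanone F6.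
   - NaH and chloromethyl methyl ether in DMF under argon give 1-{(2S)-5,8-bis(methoxymethoxy)-2-methyl-2-[4-methyl-4-(triethylsilyloxy)pentyl]-2H-chromen-6-yl}ethanone F7.
   - 4-Hydroxybenzaldehyde 15 is converted with chloromethyl methyl ether and iPr2NEt into 4-(methoxymethoxy)benzaldehyde F8.
   - Claisen–Schmidt condensation of F7 with F8 (KOH, EtOH, rt) should give (E)-1-{(2S)-5,8-bis(methoxymethoxy)-2-methyl-2-[4-methyl-4-(triethylsilyloxy)pentyl]-2H-chromen-6-yl}-3-[4-(methoxymethoxy)phenyl]prop-2-en-1-one F9.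
   - Dilute HCl in MeOH/THF at rt to 40 °C removes the three acetal ethers and the silyl ether and comes back to the route at 22.

**Further compounds**
F1 | step 8 | 2-{4-[(3S)-3,7-dimethyl-7-(triethylsilyloxy)oct-1-yn-3-yl]oxy-2,5-dimethoxyphenyl}-1,3-dioxolane | C#C[C@](C)(CCCC(C)(C)O[Si](CC)(CC)CC)Oc1cc(OC)c(C2OCCO2)cc1OC
F2 | step 8 | 2-{(2S)-5,8-dimethoxy-2-methyl-2-[4-methyl-4-(triethylsilyloxy)pentyl]-2H-chromen-6-yl}-1,3-dioxolane | CC[Si](CC)(CC)OC(C)(C)CCC[C@@]1(C)C=Cc2c(OC)c(C3OCCO3)cc(OC)c2O1
F3 | step 7 | 4-fluoro-2,5-dimethoxybenzonitrile | COc1cc(F)c(OC)cc1C#N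
F4 | step 7 | 4-{[(3S)-3,7-dimethyl-7-(triethylsilyloxy)oct-1-yn-3-yl]oxy}-2,5-dimethoxybenzonitrile | C#C[C@](C)(CCCC(C)(C)O[Si](CC)(CC)CC)Oc1cc(OC)c(C#N)cc1OC
F5 | step 14 | (2S)-6-acetyl-2-methyl-2-[4-methyl-4-(triethylsilyloxy)pentyl]-2H-chromene-5,8-dione | CC[Si](CC)(CC)OC(C)(C)CCC[C@@]1(C)C=CC2=C(O1)C(=O)C=C(C(C)=O)C2=O
F6 | step 14 | 1-{(2S)-5,8-dihydroxy-2-methyl-2-[4-methyl-4-(triethylsilyloxy)pentyl]-2H-chromen-6-yl}ethanone | CC[Si](CC)(CC)OC(C)(C)CCC[C@@]1(C)C=Cc2c(O)c(C(C)=O)cc(O)c2O1
F7 | step 14 | 1-{(2S)-5,8-bis(methoxymethoxy)-2-methyl-2-[4-methyl-4-(triethylsilyloxy)pentyl]-2H-chromen-6-yl}ethanone | CC[Si](CC)(CC)OC(C)(C)CCC[C@@]1(C)C=Cc2c(OCOC)c(C(C)=O)cc(OCOC)c2O1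
F8 | step 14 | 4-(methoxymethoxy)benzaldehyde | COCOc1ccc(C=O)cc1
F9 | step 14 | (E)-1-{(2S)-5,8-bis(methoxymethoxy)-2-methyl-2-[4-methyl-4-(triethylsilyloxy)pentyl]-2H-chromen-6-yl}-3-[4-(methoxymethoxy)phenyl]prop-2-en-1-one | CC[Si](CC)(CC)OC(C)(C)CCC[C@@]1(C)C=Cc2c(OCOC)c(C(=O)/C=C/c3ccc(OCOC)cc3)cc(OCOC)c2O1
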